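**Retrosynthetic overview**
Numbering: C1 CH–O-anisoyl, C2=C3(CH3), C4, C5, C6 C–OH, C7 CH–iPr, C8, C9 C=O, C10 C–CH3. The seven-membered ring is C1–C6 plus C10 and the five-membered ring is C6–C10.
Feature: quaternary C10 lies between the C9 ketone and the C6 carbinol. The five-membered ring is therefore 2-methylcyclopentane-1,3-dione (7) in which one of two equivalent carbonyls has taken up C5.
C5–C6 (key): SmI2 Barbier closure of the C5 iodide 9 onto one of the two diastereotopic carbonyls. The five-membered ring is bought, the seven-membered ring is the only ring formed, and C6 and C10 are set from C1.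
C1–C10: Pd-catalysed asymmetric allylic alkylation of 7 with the Z gem-bis(anisoate) 6 sets C1 and installs the ester of the target. The Z C2=C3 bond comes from the ring of lactone 1.
C7–iPr comes last: C9 ketone to C7=C8 enone, copper-catalysed isopropyl addition on the convex face, then desilylation.

Key step: step 7

Assumption: the (R,R) ligand is written in step 5. The sense of induction for this Z-trisubstituted gem-diester is assigned by analogy and has to be confirmed on 8; the antipodal ligand gives the mirror-image series.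
Remark: C1–C10 is made under neutral Pd(0) conditions for two reasons. A direct aldol of 7 with enal 4 is reversible and uphill. Building the dione by acid-mediated geminal acylation next to an allylic C1–O bond invites ionisation and a hydride shift.

**Step 1**
Reactants: 1 4-methyl-5,6-dihydro-2H-pyran-2-one
Product: 2 (Z)-5-hydroxy-N-methoxy-N,3-dimethylpent-2-enamide
Conditions: MeNH(OMe)·HCl, i-PrMgCl, THF, −20 → 0 °C
Reagents that add atoms: N,O-dimethylhydroxylamine hydrochloride, CNOC.Cl
Why: Weinreb amide formation by aminolysis of the lactone with the magnesium amide opens the ring at the acyl C–O bond, so the ring-enforced Z geometry of C2=C3 is carried into the open chain.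

**Step 2**
Reactants: 2 (Z)-5-hydroxy-N-methoxy-N,3-dimethylpent-2-enamide
Product: 3 (Z)-5-chloro-N-methoxy-N,3-dimethylpent-2-enamide
Conditions: PPh3, CCl4, CH2Cl2, 0 °C → rt
Reagents that add atoms: carbon tetrachloride, ClC(Cl)(Cl)Cl
Why: The Appel reaction turns the primary C5 alcohol into a chloride that serves as an inert placeholder for iodide through the hydride, Lewis-acid and Pd(0) steps; any O-alkylated imidate salt formed by amide participation is reopened by chloride to the same product.

**Step 3**
Reactants: 3 (Z)-5-chloro-N-methoxy-N,3-dimethylpent-2-enamide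
Product: 4 (Z)-5-chloro-3-methylpent-2-enal
Conditions: DIBAL-H, THF, −78 °C; aq. Rochelle salt
Reagents that add atoms: none
Why: Partial hydride reduction of a Weinreb amide stops at the aldehyde level, and the cold neutral work-up should keep the Z-enal from isomerising.

**Step 4**
Reactants: 4 (Z)-5-chloro-3-methylpent-2-enal; 5 4-methoxybenzoic anhydride
Product: 6 (2Z)-5-chloro-3-methylpent-2-ene-1,1-diyl bis(4-methoxybenzoate)
Conditions: Bi(OTf)3 (1 mol %), CH2Cl2, −20 °C
Reagents that add atoms: none
Why: Lewis-acid-catalysed acylal formation adds the anhydride across the aldehyde C=O, and low temperature with short contact limits rotation about C2–C3 in the activated enal.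

**Step 5**
Reactants: 6 (2Z)-5-chloro-3-methylpent-2-ene-1,1-diyl bis(4-methoxybenzoate); 7 2-methylcyclopentane-1,3-dione
Product: 8 (1R,2Z)-5-chloro-3-methyl-1-(1-methyl-2,5-dioxocyclopentyl)pent-2-en-1-yl 4-methoxybenzoate
Conditions: [Pd(allyl)Cl]2 (2.5 mol %), (R,R)-DACH-phenyl bisphosphine ligand (7.5 mol %), Et3N, CH2Cl2, 0 °C → rt
Reagents that add atoms: none
Why: In this Tsuji–Trost asymmetric allylic alkylation of an allylic gem-dicarboxylate, Pd(0) in the chiral pocket ionises one of the two enantiotopic anisoyloxy groups and the soft dione enolate attacks the oxygen-bearing terminus C1 anti to Pd rather than the fully substituted C3, which sets C1 as R, while the 3,3-disubstituted terminus resists syn/anti exchange so that the Z geometry should be kept.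

**Step 6**
Reactants: 8 (1R,2Z)-5-chloro-3-methyl-1-(1-methyl-2,5-dioxocyclopentyl)pent-2-en-1-yl 4-methoxybenzoate
Product: 9 (1R,2Z)-5-iodo-3-methyl-1-(1-methyl-2,5-dioxocyclopentyl)pent-2-en-1-yl 4-methoxybenzoate
Conditions: NaI, acetone, reflux
Reagents that add atoms: sodium iodide, [Na+].[I-]
Why: The Finkelstein exchange at primary C5 is driven by precipitation of NaCl under neutral conditions that leave the base-sensitive non-enolisable β-diketone and the allylic ester untouched.

**Step 7**
Reactants: 9 (1R,2Z)-5-iodo-3-methyl-1-(1-methyl-2,5-dioxocyclopentyl)pent-2-en-1-yl 4-methoxybenzoate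
Product: 12 (3aS,8R,8aR)-3a-hydroxy-6,8a-dimethyl-1-oxo-1,2,3,3a,4,5,8,8a-octahydroazulen-8-yl 4-methoxybenzoate (route numbering 1R,6S,10R; cis-fused; C6–OH and C10–CH3 cis; O-anisoyl trans to both), via alkylsamarium diiodide 10 (not isolated), via samarium(III) alkoxide 11 (not isolated)
Conditions: SmI2 (2.5 equiv), HMPA, THF, −78 °C, slow addition of 9 (high dilution); pH 7 buffer at −78 °C
Reagents that add atoms: none
Why: Sm(II) passes two electrons to the C5–I bond (radical, then alkylsamarium 10), and this carbon nucleophile adds to a ring carbonyl; this is the intramolecular samarium Barbier reaction of an ω-iodoalkyl ketone, run here as a group-selective addition to a 2,2-disubstituted cyclopentane-1,3-dione. The seven-membered ring closes 7-exo-trig at C=O, and the Z C2=C3 bond and quaternary C10 leave only the C1–C10, C3–C4 and C4–C5 bonds free to rotate. C6 is fixed by the tether, because C5 can reach a carbonyl only on the ring face that carries C1, so C6–OH and C10–CH3 end up cis (cis-fused hydroazulene). C10 is fixed by which carbonyl is attacked: in the chair-like cycloheptene transition state the alkenyl arm lies over the dione ring, anti to the C10 methyl, and the C1 anisoyloxy group is pseudo-equatorial (anti to the C10–C6 bond) only for attack on the carbonyl remote from it, which gives the 1R,6S,10R isomer, whereas attack on the other carbonyl forces it pseudo-axial beside the forming bond. The step also needs the iodide to be reduced before the dione (a ketyl could break the weak C1–C10 bond), addition to a ketone rather than to the ester, and survival of the β-ketol; HMPA makes iodide reduction fast at −78 °C, the electron-rich anisoate is a poor electron and nucleophile acceptor, and the cold buffered quench forestalls retro-aldol opening of alkoxide 11.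

**Step 8**
Reactants: 12 (3aS,8R,8aR)-3a-hydroxy-6,8a-dimethyl-1-oxo-1,2,3,3a,4,5,8,8a-octahydroazulen-8-yl 4-methoxybenzoate
Product: 13 (3aS,8R,8aR)-6,8a-dimethyl-1,3a-bis(trimethylsilyloxy)-3,3a,4,5,8,8a-hexahydroazulen-8-yl 4-methoxybenzoate (C6–OTMS, C8=C9 enol silane)
Conditions: TMSOTf, Et3N, CH2Cl2, −20 → 0 °C
Reagents that add atoms: trimethylsilyl trifluoromethanesulfonate, C[Si](C)(C)OS(=O)(=O)C(F)(F)F
Why: Soft enolisation with silyl triflate and amine caps the tertiary C6–OH (blocking retro-aldol) and, in the same operation, converts the C9 ketone, which is enolisable only toward C8, into its enol silane without touching a stereocentre.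

**Step 9**
Reactants: 13 (3aS,8R,8aR)-6,8a-dimethyl-1,3a-bis(trimethylsilyloxy)-3,3a,4,5,8,8a-hexahydroazulen-8-yl 4-methoxybenzoate
Product: 14 (3aS,8R,8aR)-6,8a-dimethyl-1-oxo-3a-(trimethylsilyloxy)-1,3a,4,5,8,8a-hexahydroazulen-8-yl 4-methoxybenzoate (C7=C8 enone)
Conditions: Pd(OAc)2 (1.1 equiv), MeCN, rt
Reagents that add atoms: none
Why: Saegusa–Ito oxidation of the enol silane gives the C7=C8 enone with unambiguous regiochemistry, because C10 carries no hydrogen, and phosphine-free Pd should leave the hindered allylic anisoate alone.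

**Step 10**
Reactants: 14 (3aS,8R,8aR)-6,8a-dimethyl-1-oxo-3a-(trimethylsilyloxy)-1,3a,4,5,8,8a-hexahydroazulen-8-yl 4-methoxybenzoate
Product: 15 (3S,3aS,8R,8aS)-6,8a-dimethyl-3-(propan-2-yl)-1,3a-bis(trimethylsilyloxy)-3,3a,4,5,8,8a-hexahydroazulen-8-yl 4-methoxybenzoate (iPr cis to C6–O and C10–CH3; the descriptors at C7 and C10 differ from those of 16 by CIP priority only)
Conditions: i-PrMgCl, CuBr·SMe2 (20 mol %), TMSCl, HMPA, THF, −78 °C
Reagents that add atoms: isopropylmagnesium chloride, CC(C)[Mg]Cl; chlorotrimethylsilane, C[Si](C)(C)Cl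
Why: The copper-catalysed, TMSCl-accelerated conjugate addition of the Grignard reagent should reach C7 from the convex face (the face of the small C6–OTMS and C10–CH3), because the other face is covered by C5, C1 and the anisoyloxy-bearing seven-membered ring, which sets C7; trapping as the enol silane avoids a free enolate.

**Step 11**
Reactants: 15 (3S,3aS,8R,8aS)-6,8a-dimethyl-3-(propan-2-yl)-1,3a-bis(trimethylsilyloxy)-3,3a,4,5,8,8a-hexahydroazulen-8-yl 4-methoxybenzoate
Product: 16 (3R,3aS,8R,8aR)-3a-hydroxy-6,8a-dimethyl-1-oxo-3-(propan-2-yl)-1,2,3,3a,4,5,8,8a-octahydroazulen-8-yl 4-methoxybenzoate (route numbering 1R,6S,7R,10R)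
Conditions: HF·pyridine, pyridine, THF, 0 °C
Reagents that add atoms: none
Why: Buffered fluoride desilylation frees the C9 ketone and the C6–OH without generating an alkoxide, so neither the β-ketol nor the β-acyloxy ketone can undergo retro-aldol cleavage and no stereocentre is touched.

**Compound list**
1 | 4-methyl-5,6-dihydro-2H-pyran-2-one | CC1=CC(=O)OCC1 | starting material
2 | (Z)-5-hydroxy-N-methoxy-N,3-dimethylpent-2-enamide | CON(C)C(=O)/C=C(C)\CCO | intermediate
3 | (Z)-5-chloro-N-methoxy-N,3-dimethylpent-2-enamide | CON(C)C(=O)/C=C(C)\CCCl | intermediate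
4 | (Z)-5-chloro-3-methylpent-2-enal | O=C/C=C(C)\CCCl | intermediate
5 | 4-methoxybenzoic anhydride | COc1ccc(cc1)C(=O)OC(=O)c1ccc(OC)cc1 | starting material
6 | (2Z)-5-chloro-3-methylpent-2-ene-1,1-diyl bis(4-methoxybenzoate) | COc1ccc(cc1)C(=O)OC(/C=C(C)\CCCl)OC(=O)c1ccc(OC)cc1 | intermediate
7 | 2-methylcyclopentane-1,3-dione | CC1C(=O)CCC1=O | starting material
8 | (1R,2Z)-5-chloro-3-methyl-1-(1-methyl-2,5-dioxocyclopentyl)pent-2-en-1-yl 4-methoxybenzoate | COc1ccc(cc1)C(=O)O[C@H](/C=C(C)\CCCl)C1(C)C(=O)CCC1=O | intermediate
9 | (1R,2Z)-5-iodo-3-methyl-1-(1-methyl-2,5-dioxocyclopentyl)pent-2-en-1-yl 4-methoxybenzoate (key-step precursor) | COc1ccc(cc1)C(=O)O[C@H](/C=C(C)\CCI)C1(C)C(=O)CCC1=O | intermediate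
10 | C5 alkylsamarium(III) diiodide derived from 9 | COc1ccc(cc1)C(=O)O[C@H](/C=C(C)\CC[Sm](I)I)C1(C)C(=O)CCC1=O | intermediate (not isolated)
11 | C6 samarium(III) alkoxide of 12 | COc1ccc(cc1)C(=O)O[C@@H]2C=C(C)CC[C@]3(O[Sm](I)I)CCC(=O)[C@]23C | intermediate (not isolated)
12 | cis-fused hydroazulene ketol, (3aS,8R,8aR)-3a-hydroxy-6,8a-dimethyl-1-oxo-1,2,3,3a,4,5,8,8a-octahydroazulen-8-yl 4-methoxybenzoate (key-step product) | COc1ccc(cc1)C(=O)O[C@@H]2C=C(C)CC[C@]3(O)CCC(=O)[C@]23C | intermediate
13 | C6–OTMS, C8=C9 enol silane | COc1ccc(cc1)C(=O)O[C@@H]2C=C(C)CC[C@]3(O[Si](C)(C)C)CC=C(O[Si](C)(C)C)[C@]23C | intermediate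
14 | C6–OTMS, C7=C8 enone | COc1ccc(cc1)C(=O)O[C@@H]2C=C(C)CC[C@]3(O[Si](C)(C)C)C=CC(=O)[C@]23C | intermediate
15 | C7-isopropyl adduct, C6–OTMS, C8=C9 enol silane | COc1ccc(cc1)C(=O)O[C@@H]2C=C(C)CC[C@]3(O[Si](C)(C)C)[C@@H](C(C)C)C=C(O[Si](C)(C)C)[C@]23C | intermediate
16 | (3R,3aS,8R,8aR)-3a-hydroxy-6,8a-dimethyl-1-oxo-3-(propan-2-yl)-1,2,3,3a,4,5,8,8a-octahydroazulen-8-yl 4-methoxybenzoate | COc1ccc(C(=O)O[C@@H]2C=C(C)CC[C@]3(O)[C@@H](C(C)C)CC(=O)[C@]23C)cc1 | target

Total step count: 11. Longest linear sequence: 11 steps (1 → 16); 5 and 7 are bought.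

**Steps most likely to fail**

*Step 7.*
- Electron transfer may go to the dione instead of the C–I bond, leading to carbonyl reduction or ketyl-induced breaking of the C1–C10 bond.
- The alkylsamarium may be protonated before it closes the ring.
- The C1 group may discriminate poorly between the two carbonyls.
- The samarium alkoxide may equilibrate by retro-aldol.

The fallback takes the choice of carbonyl out of the ring closure and gives it to a catalyst. It sets out from 9.
1. Oxazaborolidine-catalysed borane mono-reduction (CBS desymmetrisation of a 2,2-disubstituted cyclopentane-1,3-dione) removes the carbonyl that is to remain as C9. This gives the C9 hydroxy ketone F1, with C9–OH cis to the C1 arm.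
2. Silylation with TESOTf and 2,6-lutidine gives the triethylsilyl ether F2.
3. The same SmI2 closure now has a single carbonyl to attack, and no β-diketone enolate can be expelled. It gives the tertiary alcohol F3.
4. HF·pyridine gives the C6,C9-diol F4.
5. Dess–Martin oxidation of the secondary C9 carbinol, with the tertiary C6–OH inert, returns to 12.

*Step 5.*
- The allyl-palladium intermediate may undergo syn/anti exchange with erosion of the Z geometry.
- It may lose a β-hydrogen to give a dienyl ester while attack by the hindered enolate is slow.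
- It may be captured at oxygen.
- Ionisation of the two anisoyloxy groups may be poorly differentiated.

The fallback sets C1 first and then builds the five-membered ring on it. It sets out from 3.
1. 1-Ethoxyvinyllithium (ethyl vinyl ether, t-BuLi) gives the cross-conjugated ketone F5.
2. (S)-Me-CBS/borane reduction, with the α-branched ethoxyvinyl group as the large substituent, gives the (R)-carbinol F6.
3. 4-Methoxybenzoyl chloride with DMAP gives the anisoate F7.
4. Wet oxalic acid on silica unmasks the methyl ketone F8.
5. Geminal acylation with 1,2-bis(trimethylsilyloxy)cyclobutene (BF3·OEt2 at −78 °C, then acid-induced acyl migration) returns to 8.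

*Step 10.*
- Facial selectivity may be poor if the C6 silyl ether shields the convex face as much as the seven-membered ring shields the other one.
- Copper-mediated allylic displacement of the anisoate or 1,2-addition may compete.

The fallback replaces substrate control by catalyst control. It sets out from 14.
1. Rhodium/BINAP-catalysed Hayashi–Miyaura conjugate addition of potassium isopropenyltrifluoroborate, using the ligand enantiomer matched to delivery cis to C6–O, gives the isopropenyl ketone F9.
2. Hydrogenation with Wilkinson's catalyst saturates only the 1,1-disubstituted alkene and gives the isopropyl ketone F10.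
3. HF·pyridine returns to 16.

**Further compounds**
F1 | step 7 | C9 hydroxy ketone, iodide (C9–OH cis to the C1 arm) | COc1ccc(cc1)C(=O)O[C@H](/C=C(C)\CCI)[C@]1(C)C(=O)CC[C@@H]1O
F2 | step 7 | C9 triethylsilyl ether of F1 | COc1ccc(cc1)C(=O)O[C@H](/C=C(C)\CCI)[C@]1(C)C(=O)CC[C@@H]1O[Si](CC)(CC)CC
F3 | step 7 | cis-fused hydroazulene, C6–OH, C9–OTES | COc1ccc(cc1)C(=O)O[C@@H]2C=C(C)CC[C@]3(O)CC[C@H](O[Si](CC)(CC)CC)[C@]23C
F4 | step 7 | cis-fused hydroazulene C6,C9-diol | COc1ccc(cc1)C(=O)O[C@@H]2C=C(C)CC[C@]3(O)CC[C@H](O)[C@]23C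
F5 | step 5 | (Z)-7-chloro-2-ethoxy-5-methylhepta-1,4-dien-3-one | C=C(OCC)C(=O)/C=C(C)\CCCl
F6 | step 5 | (3R,4Z)-7-chloro-2-ethoxy-5-methylhepta-1,4-dien-3-ol | C=C(OCC)[C@H](O)/C=C(C)\CCCl
F7 | step 5 | 4-methoxybenzoate of F6 | C=C(OCC)[C@H](OC(=O)c1ccc(OC)cc1)/C=C(C)\CCCl
F8 | step 5 | (3R,4Z)-7-chloro-5-methyl-2-oxohept-4-en-3-yl 4-methoxybenzoate | CC(=O)[C@H](OC(=O)c1ccc(OC)cc1)/C=C(C)\CCCl
F9 | step 10 | C7-isopropenyl ketone, C6–OTMS | COc1ccc(cc1)C(=O)O[C@@H]2C=C(C)CC[C@]3(O[Si](C)(C)C)[C@@H](C(C)=C)CC(=O)[C@]23C
F10 | step 10 | C7-isopropyl ketone, C6–OTMS | COc1ccc(cc1)C(=O)O[C@@H]2C=C(C)CC[C@]3(O[Si](C)(C)C)[C@@H](C(C)C)CC(=O)[C@]23C
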